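Remark on numbering: germacrane numbering is used throughout (ring C1–C10, lactone carbons C11–C13, ester carbon C14 on C10, methyl C15 on C4).
Remark on the chemistry: the C8 ester is (2S,3R)-2,3-dimethyloxirane-2-carboxylate, whose two methyl groups are cis, so it is made from (E)-2-methylbut-2-en-1-ol. (S)-Glyceraldehyde acetonide is taken as a commercial chiral-pool material.

## The problem

The target is a germacranolide: a ten-membered carbocycle (C1–C10) with a trans-fused α-methylene-γ-lactone across C6–C7, a trans C4–C5 epoxide bearing the C15 methyl, a (Z)-C2=C3 alkene and a C10=C1 enoate (C14 methyl ester, C9 cis to C2). It carries an acetate on C9 and an epoxy ester on C8. Six contiguous ring stereocentres (C4 to C9) and two in the side chain must be set as one enantiomer. Only C6 needs an external source of chirality. Its hydroxyl can direct the epoxidation that fixes C4 and C5, its silyl ether can shield one face when C7 is formed, C8 forms together with C7, and C9 can be set last by reduction next to C8. The side chain is independent and needs its own asymmetric step. The ring is medium-sized and holds three rigid units, so direct closure of the ten-membered ring is unfavourable. The tertiary vinyl epoxide (acid, zerovalent palladium), the α-methylene lactone (nucleophiles), the C9 allylic acetate on an acrylate (SN2′ displacement) and the epoxy ester will not survive rough treatment. The enabling feature is that C8 carries oxygen and sits next to the C9 carbonyl, while C7 carries the C11(=C13)–C12 propenoate. This homoallylic alcohol pattern is the product of a [2,3]-Wittig shift, and reconnecting O8 to C13 turns the ten-membered ring into a thirteen-membered ether that is far easier to close.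

## Retrosynthesis

**Lactone last (34 from 32 via 33).** The acyl–oxygen bond C12–O6 is cut first. The α-methylene lactone is the group most exposed to nucleophiles, so it is kept open as a methyl propenoate with O6 silylated until the end. The forward step asks only for fluoride desilylation; the C6 alkoxide of 33 should then close the five-membered ring.

**C9 and C10=C1 (32 from 31, 30, 27).** The acetate 32 comes from alcohol 31 and this from ketone 30 by 1,2-reduction. The C10=C1 bond of 30 is traced to the saturated β-keto ester 27 by selenoxide elimination (selenide 28, selenoxide 29). Placing C9 at the ketone level and C10–C1 saturated is what makes C8 acidifiable for the key step. The forward steps ask for 1,2- over conjugate reduction and for hydride delivery anti to the C8 ester.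

**Side chain (27 from 22 and 25).** The C8 ester C–O bond is cut, giving the ten-membered hydroxy keto ester 22 and acid 25 (activated as mixed anhydride 26). Acid 25 comes from epoxy alcohol 24, and this from tiglyl alcohol 23 by Sharpless epoxidation. A convergent ester bond keeps the second epoxide out of all earlier steps.

**Key disconnection (22 from 21).** The C7–C8 bond is cut and O8 is joined to C13, with the double bond moved from C11=C13 to C7=C11. This is the retro-[2,3]-Wittig shift, and it gives the thirteen-membered allyl ether 21.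
- The neighbouring cut C6–C7 (allyl metal plus aldehyde) would need a C8 aldehyde next to the C9 carbonyl.
- A cut at C10–C1 would demand direct ten-ring closure.
- The chosen cut removes two stereocentres, replaces a medium ring by a large one, and leaves C6 as the controlling centre.
- The forward reaction must be γ-selective for the dianion, use one alkene face, and must not let the C8 alkoxide attack the C12 ester.

**Macrocycle (21 from 20 and 19).** The cis C2=C3 alkene is taken back to the alkyne 20, and the ring is opened at C10–C1 to the propargylic bromide 19. Closing the ring by C-alkylation of the β-keto ester uses its most acidic position, so no extra activating group is needed. The alkyne is carried until the ring is closed because a propargylic C1 hydroxyl cannot reach the epoxide, while its cis-alkene counterpart can cyclise onto C4.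

**Ether (19 from 18, 17; 17 from 15 and 16).** Bromide 19 comes from alcohol 18, and this from the 4-methoxybenzyl ether 17. The C8–O bond of 17 is cut to the allylic alcohol 15 and methyl 4-chloroacetoacetate 16, which brings C8, C9, C10 and C14 in one piece.

**Propenoate (15 from 14, 13, 12; 12 from 10 and 11).** Alcohol 15 comes from acetate 14 and bromide 13. Bromide 13 is the allylic transposition product of the Morita–Baylis–Hillman adduct 12, which is cut at C7–C11 into aldehyde 10 and methyl acrylate 11. The transposition fixes the needed geometry (C6 cis to C13) without a stereoselective olefination.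

**Epoxide and C6 (10 from 9, 8, 7, 6).** Aldehyde 10 comes from the bis-silyl ether 9 by direct oxidation of the primary triethylsilyl ether. The epoxide of 8 is cut to the allylic alcohol 7, where the free C6 hydroxyl and the C15 methyl cis to it should give the threo epoxy alcohol. Alcohol 7 is the primary silyl ether of diol 6. Triisopropylsilyl is placed on O6 because neighbouring alkoxides appear later (steps 13 and 18) and a smaller silyl group could migrate.

**Carbon chain (6 from 5, 4, 3, 2, 1).** Diol 6 comes from acetonide 5. The ether 5 comes from propargylic alcohol 4, whose C1 is formaldehyde and whose alkyne comes from dibromodiene 3 and enal 2. The C4=C5 bond of 2 is cut by a Wittig disconnection to (S)-glyceraldehyde acetonide 1, the only chiral-pool centre of the ring.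

## Roads not taken

**Alternative 1:** The cut goes through C5–C6 and C9–C10 at once. In the forward sense the tropone A1 and the diene A2 would combine in a thermal [6+4] cycloaddition to the exo bicyclo[4.4.1] adduct A3. In A3 the C6 and C9 acetoxy groups and an oxygen on C5 are in place, and the bridging carbonyl could later become the C14 ester.
- Merits: two ring bonds, the ten-membered periphery and four stereocentres form in one step from flat, cheap partners, with no macrocyclisation. In ring construction this is clearly shorter than the seventeen steps needed here before the ring exists.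
- Weak points: A3 is racemic unless an enantioselective variant is found. Bonding at the fully substituted, oxygen-bearing tropone carbon is the less favoured mode, and [4+2] addition competes. After the cycloaddition the C1=C2/C3=C4 diene must be moved to C10=C1/C2=C3 with an epoxide at C4–C5. C5 is over-oxidised once the bridge is opened. C7 lacks its three-carbon branch and C8 its oxygen.
- Comparison: Alternative 1 wins on brevity of ring formation. The chosen plan sets against it a secured absolute configuration, every ring stereocentre traced to C6, and a key step after which only functional-group changes remain.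

**Alternative 2:** The ring is seen as the fragmentation product of a decalin in which C3 and C8 are bonded. Forward, the tosylhydrazone of the ring-fusion epoxy ketone A4 would undergo Eschenmoser–Tanabe fragmentation to the cycloalkynone A5, with the C2≡C3 alkyne and the C8 ketone.
- Merits: ten-membered ynones are a well-established outcome of this fragmentation, there is no entropic penalty, the stereocentres C4–C7 and C9 are set on a rigid bicycle, and the alkyne leads directly to the cis C2=C3 alkene. In reliability of the ring-forming event this road is better than the chosen one, whose key step has no direct precedent.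
- Weak points: A4 is a decalin with eight stereocentres, a tetrasubstituted epoxide and a quaternary oxygenated C4, so the difficulty is moved rather than removed. After fragmentation the C4/C5 acetonide must become the epoxide, the C8 ketone must be reduced with control, C10=C1 must be introduced and C13 added by methylenation.
- Comparison: the chosen plan sets against the safer ring formation a much simpler acyclic precursor, and a rearrangement that delivers C7, C8, the C8 hydroxyl and the complete α-methylene ester in one event.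

**Alternative 3:** The C1(10),C2,C4 triene is seen as the open form of a cyclohexadiene, cutting C5–C10 in the retro sense. Forward, irradiation of the cis-fused hexalin A6 would open the ring in conrotatory fashion to the triene A7, which already carries the lactone, the C9 acetate and a C8 silyl ether.
- Merits: A7 is closer to the target than any intermediate of the other plans. Only epoxidation of C4=C5 and exchange of the C8 group would remain, and A6 is built by six-ring chemistry. In length of the endgame this road is better.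
- Weak points: the diene–triene pair reaches a photostationary state, and the triene can reclose thermally or isomerise photochemically. The sense of rotation must place the trans double bond at C4=C5 and the cis one at C10=C1, which the quaternary C10 does not obviously ensure. The acrylate lactone absorbs in the same region. The last epoxidation must pick both the alkene and its face on a flexible ring.
- Comparison: the chosen plan gives up the short endgame. In return its key step is a ground-state reaction at low temperature that can be driven to completion, and the epoxide is set early under control of the C6 hydroxyl.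

Key step: step 18

## Route

Step 1
Reactants: 1 (S)-2,2-dimethyl-1,3-dioxolane-4-carbaldehyde
Product: 2 (E)-3-[(4R)-2,2-dimethyl-1,3-dioxolan-4-yl]-2-methylprop-2-enal
Conditions: Ph3P=C(CH3)CHO, toluene, 80 °C
Reagents that add atoms: 2-(triphenylphosphoranylidene)propanal, CC(C=O)=P(c1ccccc1)(c1ccccc1)c1ccccc1
Why: Wittig olefination with a formyl-stabilised ylide should give the (E)-trisubstituted enal under neutral, salt-free conditions, so the α-alkoxy aldehyde is not epimerised; the stereocentre (future C6) comes from the chiral pool.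

Step 2
Reactants: 2 (E)-3-[(4R)-2,2-dimethyl-1,3-dioxolan-4-yl]-2-methylprop-2-enal
Product: 3 (4R)-4-[(1E)-4,4-dibromo-2-methylbuta-1,3-dien-1-yl]-2,2-dimethyl-1,3-dioxolane
Conditions: CBr4, PPh3, Et3N, CH2Cl2, 0 °C
Reagents that add atoms: tetrabromomethane, BrC(Br)(Br)Br
Why: First stage of the Corey–Fuchs sequence (dibromoolefination); the amine keeps the medium non-acidic for the acetonide.

Step 3
Reactants: 3 (4R)-4-[(1E)-4,4-dibromo-2-methylbuta-1,3-dien-1-yl]-2,2-dimethyl-1,3-dioxolane
Product: 4 (4E)-5-[(4R)-2,2-dimethyl-1,3-dioxolan-4-yl]-4-methylpent-4-en-2-yn-1-ol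
Conditions: n-BuLi (2.2 equiv), THF, −78 °C; (CH2O)n, −78 °C → rt; aq. NH4Cl
Reagents that add atoms: paraformaldehyde (formaldehyde), C=O
Why: Second stage of the Corey–Fuchs sequence: bromine–lithium exchange and 1,2-shift give the lithium acetylide, which is hydroxymethylated by formaldehyde to install C1; the (E)-alkene is not touched.

Step 4
Reactants: 4 (4E)-5-[(4R)-2,2-dimethyl-1,3-dioxolan-4-yl]-4-methylpent-4-en-2-yn-1-ol
Product: 5 (4R)-4-[(1E)-5-[(4-methoxybenzyl)oxy]-2-methylpent-1-en-3-yn-1-yl]-2,2-dimethyl-1,3-dioxolane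
Conditions: NaH, 4-MeOC6H4CH2Cl, Bu4NI (cat.), THF–DMF, 0 °C → rt
Reagents that add atoms: 4-methoxybenzyl chloride, COc1ccc(CCl)cc1
Why: Williamson etherification; the 4-methoxybenzyl ether can later be removed oxidatively without acid.

Step 5
Reactants: 5 (4R)-4-[(1E)-5-[(4-methoxybenzyl)oxy]-2-methylpent-1-en-3-yn-1-yl]-2,2-dimethyl-1,3-dioxolane
Product: 6 (2R,3E)-7-[(4-methoxybenzyl)oxy]-4-methylhept-3-en-5-yne-1,2-diol
Conditions: AcOH–H2O (4:1), rt
Reagents that add atoms: none
Why: Acid-catalysed acetal hydrolysis; the propargylic benzyl-type ether and the enyne are stable to aqueous acetic acid, and the allylic C6–O bond should not ionise under these mild conditions.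

Step 6
Reactants: 6 (2R,3E)-7-[(4-methoxybenzyl)oxy]-4-methylhept-3-en-5-yne-1,2-diol
Product: 7 (2R,3E)-7-[(4-methoxybenzyl)oxy]-4-methyl-1-[(triethylsilyl)oxy]hept-3-en-5-yn-2-ol
Conditions: Et3SiCl (1.05 equiv), imidazole, CH2Cl2, −40 °C
Reagents that add atoms: chlorotriethylsilane, CC[Si](Cl)(CC)CC
Why: Silylation selective for the primary hydroxyl on steric grounds; this leaves the C6 hydroxyl as the only hydrogen-bond donor for the next step.

Step 7
Reactants: 7 (2R,3E)-7-[(4-methoxybenzyl)oxy]-4-methyl-1-[(triethylsilyl)oxy]hept-3-en-5-yn-2-ol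
Product: 8 (2S,3R,4R)-3,4-epoxy-7-[(4-methoxybenzyl)oxy]-4-methyl-1-[(triethylsilyl)oxy]hept-5-yn-2-ol
Conditions: mCPBA, NaHCO3, CH2Cl2, 0 °C
Reagents that add atoms: 3-chloroperoxybenzoic acid, OOC(=O)c1cccc(Cl)c1
Why: Hydroxyl-directed peracid epoxidation: the C15 methyl cis to C6 forces the C6–H bond to eclipse the alkene (1,3-allylic strain), and the peracid hydrogen-bonded to the C6 hydroxyl attacks the face syn to it, which should give the threo epoxy alcohol with (4R,5R) configuration. The alkyne and the arene are inert to the peracid.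

Step 8
Reactants: 8 (2S,3R,4R)-3,4-epoxy-7-[(4-methoxybenzyl)oxy]-4-methyl-1-[(triethylsilyl)oxy]hept-5-yn-2-ol
Product: 9 (2S,3R,4R)-3,4-epoxy-7-[(4-methoxybenzyl)oxy]-4-methyl-1-[(triethylsilyl)oxy]-2-[(triisopropylsilyl)oxy]hept-5-yne
Conditions: i-Pr3SiOTf, 2,6-lutidine, CH2Cl2, −78 → 0 °C
Reagents that add atoms: triisopropylsilyl trifluoromethanesulfonate, CC(C)[Si](OS(=O)(=O)C(F)(F)F)(C(C)C)C(C)C
Why: Silyl triflate with a hindered base silylates the hindered secondary alcohol at low temperature; the triisopropylsilyl group is chosen because it resists transfer to the neighbouring alkoxides formed in steps 13 and 18.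

Step 9
Reactants: 9 (2S,3R,4R)-3,4-epoxy-7-[(4-methoxybenzyl)oxy]-4-methyl-1-[(triethylsilyl)oxy]-2-[(triisopropylsilyl)oxy]hept-5-yne
Product: 10 (2R,3R,4R)-3,4-epoxy-7-[(4-methoxybenzyl)oxy]-4-methyl-2-[(triisopropylsilyl)oxy]hept-5-ynal
Conditions: (COCl)2, DMSO, CH2Cl2, −78 → −40 °C; Et3N, −78 → 0 °C
Reagents that add atoms: none
Why: Swern oxidation in which the chlorosulfonium reagent cleaves the primary triethylsilyl ether and oxidises that carbon in the same flask, while the secondary triisopropylsilyl ether stays; no separate deprotection is needed.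

Step 10
Reactants: 10 (2R,3R,4R)-3,4-epoxy-7-[(4-methoxybenzyl)oxy]-4-methyl-2-[(triisopropylsilyl)oxy]hept-5-ynal; 11 methyl acrylate
Product: 12 methyl (4S,5R,6R)-5,6-epoxy-3-hydroxy-9-[(4-methoxybenzyl)oxy]-6-methyl-2-methylidene-4-[(triisopropylsilyl)oxy]non-7-ynoate (both C3 epimers)
Conditions: methyl acrylate (10 equiv), DABCO (1 equiv), 1,4-dioxane–H2O (1:1), rt
Reagents that add atoms: none
Why: Morita–Baylis–Hillman reaction; α-oxygenated aldehydes are activated electrophiles for the amine–acrylate zwitterion. The configuration of the new carbinol (C7) does not matter because it is erased in step 11.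

Step 11
Reactants: 12 methyl (4S,5R,6R)-5,6-epoxy-3-hydroxy-9-[(4-methoxybenzyl)oxy]-6-methyl-2-methylidene-4-[(triisopropylsilyl)oxy]non-7-ynoate
Product: 13 methyl (2Z,4S,5R,6R)-2-(bromomethyl)-5,6-epoxy-9-[(4-methoxybenzyl)oxy]-6-methyl-4-[(triisopropylsilyl)oxy]non-2-en-7-ynoate
Conditions: NBS, Me2S, CH2Cl2, 0 °C → rt
Reagents that add atoms: N-bromosuccinimide, O=C1CCC(=O)N1Br
Why: Corey–Kim-type activation of the allylic alcohol and SN2′ attack of bromide move the double bond into conjugation; acrylate-derived adducts give the (Z)-2-(bromomethyl)alkenoate, that is C6 cis to C13, because the ester prefers the position trans to the C6 substituent.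

Step 12
Reactants: 13 methyl (2Z,4S,5R,6R)-2-(bromomethyl)-5,6-epoxy-9-[(4-methoxybenzyl)oxy]-6-methyl-4-[(triisopropylsilyl)oxy]non-2-en-7-ynoate
Product: 15 methyl (2E,4S,5R,6R)-5,6-epoxy-2-(hydroxymethyl)-9-[(4-methoxybenzyl)oxy]-6-methyl-4-[(triisopropylsilyl)oxy]non-2-en-7-ynoate, via allylic acetate 14 (not isolated)
Conditions: KOAc, DMF, rt; then MeOH, K2CO3 (cat.), 0 °C
Reagents that add atoms: potassium acetate, CC(=O)[O-].[K+]
Why: SN2 displacement of the primary allylic bromide by acetate, then base-catalysed methanolysis of the acetate in the same flask; the alkene geometry is retained and the methyl esters are unchanged by methoxide.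

Step 13
Reactants: 15 methyl (2E,4S,5R,6R)-5,6-epoxy-2-(hydroxymethyl)-9-[(4-methoxybenzyl)oxy]-6-methyl-4-[(triisopropylsilyl)oxy]non-2-en-7-ynoate; 16 methyl 4-chloro-3-oxobutanoate
Product: 17 methyl (2E,4S,5R,6R)-5,6-epoxy-2-[(4-methoxy-2,4-dioxobutoxy)methyl]-9-[(4-methoxybenzyl)oxy]-6-methyl-4-[(triisopropylsilyl)oxy]non-2-en-7-ynoate
Conditions: NaH (2.2 equiv), THF, 0 °C → rt; aq. NH4Cl
Reagents that add atoms: none
Why: Williamson etherification: the sodium alkoxide displaces chloride from the sodium enolate of the chloroacetoacetate, the standard route to 4-alkoxyacetoacetates; two equivalents of NaH are needed because the β-keto ester is deprotonated first.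

Step 14
Reactants: 17 methyl (2E,4S,5R,6R)-5,6-epoxy-2-[(4-methoxy-2,4-dioxobutoxy)methyl]-9-[(4-methoxybenzyl)oxy]-6-methyl-4-[(triisopropylsilyl)oxy]non-2-en-7-ynoate
Product: 18 methyl (2E,4S,5R,6R)-5,6-epoxy-9-hydroxy-2-[(4-methoxy-2,4-dioxobutoxy)methyl]-6-methyl-4-[(triisopropylsilyl)oxy]non-2-en-7-ynoate
Conditions: DDQ, CH2Cl2–pH 7 buffer (10:1), 0 °C
Reagents that add atoms: none
Why: Oxidative cleavage of the 4-methoxybenzyl ether under buffered conditions; the propargylic alcohol that is released cannot reach the epoxide.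

Step 15
Reactants: 18 methyl (2E,4S,5R,6R)-5,6-epoxy-9-hydroxy-2-[(4-methoxy-2,4-dioxobutoxy)methyl]-6-methyl-4-[(triisopropylsilyl)oxy]non-2-en-7-ynoate
Product: 19 methyl (2E,4S,5R,6R)-9-bromo-5,6-epoxy-2-[(4-methoxy-2,4-dioxobutoxy)methyl]-6-methyl-4-[(triisopropylsilyl)oxy]non-2-en-7-ynoate
Conditions: CBr4, PPh3, CH2Cl2, −20 °C
Reagents that add atoms: tetrabromomethane, BrC(Br)(Br)Br
Why: Appel bromination of the primary propargylic alcohol under neutral conditions.

Step 16
Reactants: 19 methyl (2E,4S,5R,6R)-9-bromo-5,6-epoxy-2-[(4-methoxy-2,4-dioxobutoxy)methyl]-6-methyl-4-[(triisopropylsilyl)oxy]non-2-en-7-ynoate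
Product: 20 thirteen-membered cyclic γ-allyloxy β-keto ester with C2≡C3 triple bond (enol form; 4R,5R-epoxide; 6S-triisopropylsilyloxy; C6 cis to C13 on C7=C11)
Conditions: Cs2CO3, MeCN, 1 mM (slow addition), rt
Reagents that add atoms: none
Why: Intramolecular C-alkylation of the β-keto ester enolate by the propargylic bromide (exo-tet closure of the thirteen-membered ring) under high dilution; stabilised enolates alkylate on carbon with propargylic and allylic bromides, and this closure is established for rings of this size.

Step 17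
Reactants: 20 thirteen-membered cyclic γ-allyloxy β-keto ester with C2≡C3 triple bond
Product: 21 thirteen-membered cyclic γ-allyloxy β-keto ester with (Z)-C2=C3 double bond (enol form; 4R,5R,6S)
Conditions: H2 (1 atm), Pd/CaCO3 poisoned with Pb(OAc)2 (Lindlar catalyst), quinoline, EtOAc, rt
Reagents that add atoms: none
Why: Lindlar semihydrogenation: syn addition of hydrogen gives the cis alkene; the trisubstituted enoate, the enol and the epoxide should not be reduced on the poisoned catalyst.

Step 18
Reactants: 21 thirteen-membered cyclic γ-allyloxy β-keto ester with (Z)-C2=C3 double bond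
Product: 22 ten-membered β-keto ester (enol form) with (8S)-hydroxyl and (7R)-[1-(methoxycarbonyl)ethenyl] group; (Z)-C2=C3; (4R,5R)-epoxide; (6S)-triisopropylsilyloxy
Conditions: LiN(iPr)2 (2.3 equiv), THF, −78 → −40 °C; AcOH, −78 °C
Reagents that add atoms: none
Why: Proposed new method: two equivalents of LiN(iPr)2 convert the β-keto ester into its dianion, whose γ-carbon C8 (α to the ether oxygen) bonds to C7 across the five-atom array C8–O–C13–C11=C7 while the O–C13 bond breaks and the C11=C13 double bond forms, a suprafacial six-electron [2,3]-Wittig shift; the closest known reactions are the [2,3]-Wittig ring contraction of thirteen-membered allylic and propargylic ethers to cyclodecenols and the enolate [2,3]-Wittig shift of open-chain α-allyloxy carbonyl compounds. The ten-membered ring closes by ring contraction, the new C7–C8 bond spanning the thirteen-membered ring through a five-membered envelope transition state; a stepwise 5-endo-trig conjugate addition followed by loss of the β-alkoxide would lead to the same product, so the outcome does not depend on concertedness. C8 is set by the geometry of the chelated (Z)-dienolate and C7 by the alkene face that is attacked; the ring-cis geometry of C7=C11 (C6 cis to C13) places C11 and the C8 oxygen syn. The face is chosen by C6: with the C6–H bond eclipsing the alkene, the carbanion should approach anti to the triisopropylsilyloxy group, which gives (7R,8S). The step needs γ-selectivity of the dianion over an oxy-Claisen-type shift through C9 and over a [1,2]-shift; the large coefficient at the terminal carbon of the dienolate and the fact that only the γ-pathway keeps the β-keto ester enolate intact should secure it. The cold acetic acid quench is needed so that the C8 alkoxide, which is cis to the propenoate, does not close onto the C12 ester.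

Step 19
Reactants: 23 (E)-2-methylbut-2-en-1-ol
Product: 24 [(2R,3R)-2,3-dimethyloxiran-2-yl]methanol
Conditions: Ti(OiPr)4 (10 mol %), D-(−)-diisopropyl tartrate (12 mol %), t-BuOOH, 4 Å molecular sieves, CH2Cl2, −20 °C
Reagents that add atoms: tert-butyl hydroperoxide, CC(C)(C)OO
Why: Sharpless asymmetric epoxidation of the (E)-trisubstituted allylic alcohol; the D-(−)-tartrate should deliver oxygen to the face that gives the (2R,3R)-epoxy alcohol, and the alkene geometry fixes the cis relation of the two methyl groups.

Step 20
Reactants: 24 [(2R,3R)-2,3-dimethyloxiran-2-yl]methanol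
Product: 25 (2S,3R)-2,3-dimethyloxirane-2-carboxylic acid
Conditions: TEMPO (cat.), PhI(OAc)2, MeCN–H2O (1:1), rt
Reagents that add atoms: water, O
Why: Oxoammonium oxidation of the primary alcohol through the aldehyde hydrate to the acid under near-neutral conditions that spare the epoxide; the C2 descriptor changes to S only through the priority rules.

Step 21
Reactants: 22 ten-membered β-keto ester with (8S)-hydroxyl; 25 (2S,3R)-2,3-dimethyloxirane-2-carboxylic acid
Product: 27 C8 (2S,3R)-2,3-dimethyloxirane-2-carboxylate of the ten-membered β-keto ester (enol form), via mixed anhydride 26 (not isolated)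
Conditions: 25, 2,4,6-Cl3C6H2COCl, Et3N, THF, 0 °C; then 22, DMAP, toluene, rt
Reagents that add atoms: none
Why: Yamaguchi esterification: the mixed anhydride of the hindered acid acylates the C8 hydroxyl under DMAP catalysis; the intramolecularly hydrogen-bonded enol is the poorer nucleophile. Prompt acylation also removes the hydroxyl that could lactonise onto C12.

Step 22
Reactants: 27 C8 (2S,3R)-2,3-dimethyloxirane-2-carboxylate of the ten-membered β-keto ester
Product: 30 ten-membered C9 ketone with C10=C1 double bond (C9 cis to C2) and (Z)-C2=C3, via C10 phenylselenide 28 (not isolated), via C10 selenoxide 29 (not isolated)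
Conditions: PhSeCl, pyridine, CH2Cl2, 0 °C; then 30% H2O2, 0 °C → rt
Reagents that add atoms: none
Why: α-Selenenylation of the β-keto ester enol by the PhSeCl–pyridine complex, which does not add to the alkenes, then oxidation and selenoxide syn-elimination; only C1 carries β-hydrogens, so the new double bond must be C10=C1. The ring-cis diene is expected as the less strained isomer of an easily equilibrated alkylidene β-keto ester.

Step 23
Reactants: 30 ten-membered C9 ketone with C10=C1 double bond
Product: 31 (9S)-alcohol of the ten-membered dienoate (C8 epoxy ester; C6 silyl ether; C7 propenoate)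
Conditions: NaBH4, CeCl3·7H2O, MeOH, −78 °C
Reagents that add atoms: none
Why: Luche reduction: the CeCl3-activated ketone should be attacked in 1,2-fashion by the hard methoxyborohydride in preference to conjugate addition, as in the reduction of alkylidene β-keto esters to hydroxy acrylates. Hydride is expected anti to the C8 acyloxy group (Felkin–Anh) from the outer face of the ring, which gives (9S).

Step 24
Reactants: 31 (9S)-alcohol of the ten-membered dienoate
Product: 32 (9S)-acetate of the ten-membered dienoate
Conditions: Ac2O, pyridine, DMAP (cat.), CH2Cl2, 0 °C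
Reagents that add atoms: acetic anhydride, CC(=O)OC(C)=O
Why: DMAP-catalysed acetylation of the secondary allylic alcohol at low temperature, where acyl transfer from O8 and SN2′ attack on the new allylic acetate should not compete.

Step 25
Reactants: 32 (9S)-acetate of the ten-membered dienoate
Product: 34 CNP0229507.7 (target), via C6 hydroxy ester 33 (not isolated)
Conditions: Bu4NF, THF, 0 °C → rt
Reagents that add atoms: none
Why: Fluoride cleaves the Si–O bond and the C6 alkoxide closes onto the C12 methyl ester (5-exo-trig lactonisation) to the trans-fused α-methylene-γ-lactone; the irreversible ring closure removes the alkoxide before it can open the neighbouring epoxide.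

## Compound list

1 | (S)-2,2-dimethyl-1,3-dioxolane-4-carbaldehyde | O=C[C@H]1OC(C)(C)OC1 | starting material
2 | (E)-3-[(4R)-2,2-dimethyl-1,3-dioxolan-4-yl]-2-methylprop-2-enal | O=C/C(C)=C/[C@H]1OC(C)(C)OC1 | intermediate
3 | (4R)-4-[(1E)-4,4-dibromo-2-methylbuta-1,3-dien-1-yl]-2,2-dimethyl-1,3-dioxolane | BrC(Br)=C/C(C)=C/[C@H]1OC(C)(C)OC1 | intermediate
4 | (4E)-5-[(4R)-2,2-dimethyl-1,3-dioxolan-4-yl]-4-methylpent-4-en-2-yn-1-ol | OCC#C/C(C)=C/[C@H]1OC(C)(C)OC1 | intermediate
5 | (4R)-4-[(1E)-5-[(4-methoxybenzyl)oxy]-2-methylpent-1-en-3-yn-1-yl]-2,2-dimethyl-1,3-dioxolane | COc1ccc(COCC#C/C(C)=C/[C@H]2OC(C)(C)OC2)cc1 | intermediate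
6 | (2R,3E)-7-[(4-methoxybenzyl)oxy]-4-methylhept-3-en-5-yne-1,2-diol | COc1ccc(COCC#C/C(C)=C/[C@@H](O)CO)cc1 | intermediate
7 | (2R,3E)-7-[(4-methoxybenzyl)oxy]-4-methyl-1-[(triethylsilyl)oxy]hept-3-en-5-yn-2-ol | COc1ccc(COCC#C/C(C)=C/[C@@H](O)CO[Si](CC)(CC)CC)cc1 | intermediate
8 | (2S,3R,4R)-3,4-epoxy-7-[(4-methoxybenzyl)oxy]-4-methyl-1-[(triethylsilyl)oxy]hept-5-yn-2-ol | COc1ccc(COCC#C[C@@]2(C)O[C@@H]2[C@@H](O)CO[Si](CC)(CC)CC)cc1 | intermediate
9 | (2S,3R,4R)-3,4-epoxy-7-[(4-methoxybenzyl)oxy]-4-methyl-1-[(triethylsilyl)oxy]-2-[(triisopropylsilyl)oxy]hept-5-yne | COc1ccc(COCC#C[C@@]2(C)O[C@@H]2[C@@H](O[Si](C(C)C)(C(C)C)C(C)C)CO[Si](CC)(CC)CC)cc1 | intermediate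
10 | (2R,3R,4R)-3,4-epoxy-7-[(4-methoxybenzyl)oxy]-4-methyl-2-[(triisopropylsilyl)oxy]hept-5-ynal | COc1ccc(COCC#C[C@@]2(C)O[C@@H]2[C@@H](O[Si](C(C)C)(C(C)C)C(C)C)C=O)cc1 | intermediate
11 | methyl acrylate | C=CC(=O)OC | starting material
12 | methyl (4S,5R,6R)-5,6-epoxy-3-hydroxy-9-[(4-methoxybenzyl)oxy]-6-methyl-2-methylidene-4-[(triisopropylsilyl)oxy]non-7-ynoate (both C3 epimers) | COc1ccc(COCC#C[C@@]2(C)O[C@@H]2[C@@H](O[Si](C(C)C)(C(C)C)C(C)C)C(O)C(=C)C(=O)OC)cc1 | intermediate
13 | methyl (2Z,4S,5R,6R)-2-(bromomethyl)-5,6-epoxy-9-[(4-methoxybenzyl)oxy]-6-methyl-4-[(triisopropylsilyl)oxy]non-2-en-7-ynoate | COc1ccc(COCC#C[C@@]2(C)O[C@@H]2[C@@H](O[Si](C(C)C)(C(C)C)C(C)C)/C=C(C(=O)OC)\CBr)cc1 | intermediate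
14 | methyl (2E,4S,5R,6R)-2-(acetoxymethyl)-5,6-epoxy-9-[(4-methoxybenzyl)oxy]-6-methyl-4-[(triisopropylsilyl)oxy]non-2-en-7-ynoate | COc1ccc(COCC#C[C@@]2(C)O[C@@H]2[C@@H](O[Si](C(C)C)(C(C)C)C(C)C)/C=C(C(=O)OC)\COC(C)=O)cc1 | intermediate
15 | methyl (2E,4S,5R,6R)-5,6-epoxy-2-(hydroxymethyl)-9-[(4-methoxybenzyl)oxy]-6-methyl-4-[(triisopropylsilyl)oxy]non-2-en-7-ynoate | COc1ccc(COCC#C[C@@]2(C)O[C@@H]2[C@@H](O[Si](C(C)C)(C(C)C)C(C)C)/C=C(C(=O)OC)\CO)cc1 | intermediate
16 | methyl 4-chloro-3-oxobutanoate (methyl 4-chloroacetoacetate) | COC(=O)CC(=O)CCl | starting material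
17 | methyl (2E,4S,5R,6R)-5,6-epoxy-2-[(4-methoxy-2,4-dioxobutoxy)methyl]-9-[(4-methoxybenzyl)oxy]-6-methyl-4-[(triisopropylsilyl)oxy]non-2-en-7-ynoate | COc1ccc(COCC#C[C@@]2(C)O[C@@H]2[C@@H](O[Si](C(C)C)(C(C)C)C(C)C)/C=C(C(=O)OC)\COCC(=O)CC(=O)OC)cc1 | intermediate
18 | methyl (2E,4S,5R,6R)-5,6-epoxy-9-hydroxy-2-[(4-methoxy-2,4-dioxobutoxy)methyl]-6-methyl-4-[(triisopropylsilyl)oxy]non-2-en-7-ynoate | OCC#C[C@@]1(C)O[C@@H]1[C@@H](O[Si](C(C)C)(C(C)C)C(C)C)/C=C(C(=O)OC)\COCC(=O)CC(=O)OC | intermediate
19 | methyl (2E,4S,5R,6R)-9-bromo-5,6-epoxy-2-[(4-methoxy-2,4-dioxobutoxy)methyl]-6-methyl-4-[(triisopropylsilyl)oxy]non-2-en-7-ynoate | BrCC#C[C@@]1(C)O[C@@H]1[C@@H](O[Si](C(C)C)(C(C)C)C(C)C)/C=C(C(=O)OC)\COCC(=O)CC(=O)OC | intermediate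
20 | thirteen-membered cyclic γ-allyloxy β-keto ester with C2≡C3 triple bond (enol form; 4R,5R-epoxide; 6S-triisopropylsilyloxy; C6 cis to C13 on C7=C11; C13–O–C8 ether) | O/C1=C(\C(=O)OC)CC#C[C@@]2(C)O[C@@H]2[C@@H](O[Si](C(C)C)(C(C)C)C(C)C)/C=C(C(=O)OC)\COC1 | intermediate
21 | thirteen-membered cyclic γ-allyloxy β-keto ester with (Z)-C2=C3 double bond (enol form; 4R,5R,6S); precursor of the key step | O/C1=C(\C(=O)OC)C/C=C\[C@@]2(C)O[C@@H]2[C@@H](O[Si](C(C)C)(C(C)C)C(C)C)/C=C(C(=O)OC)\COC1 | intermediate
22 | ten-membered β-keto ester (enol form) with (8S)-hydroxyl, (7R)-[1-(methoxycarbonyl)ethenyl], (Z)-C2=C3, (4R,5R)-epoxide, (6S)-triisopropylsilyloxy; product of the key step | O/C1=C(\C(=O)OC)C/C=C\[C@@]2(C)O[C@@H]2[C@@H](O[Si](C(C)C)(C(C)C)C(C)C)[C@H](C(=C)C(=O)OC)[C@@H]1O | intermediate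
23 | (E)-2-methylbut-2-en-1-ol (tiglyl alcohol) | C/C=C(\C)CO | starting material
24 | [(2R,3R)-2,3-dimethyloxiran-2-yl]methanol | OC[C@@]1(C)O[C@@H]1C | intermediate
25 | (2S,3R)-2,3-dimethyloxirane-2-carboxylic acid | OC(=O)[C@@]1(C)O[C@@H]1C | intermediate
26 | (2S,3R)-2,3-dimethyloxirane-2-carboxylic 2,4,6-trichlorobenzoic anhydride | O=C(OC(=O)[C@@]1(C)O[C@@H]1C)c1c(Cl)cc(Cl)cc1Cl | intermediate
27 | C8 (2S,3R)-2,3-dimethyloxirane-2-carboxylate of 22 (enol form) | O/C1=C(\C(=O)OC)C/C=C\[C@@]2(C)O[C@@H]2[C@@H](O[Si](C(C)C)(C(C)C)C(C)C)[C@H](C(=C)C(=O)OC)[C@@H]1OC(=O)[C@@]3(C)O[C@@H]3C | intermediate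
28 | C10 phenylselenide of 27 (keto form; C10 epimers) | O=C1C(C(=O)OC)([Se]c3ccccc3)C/C=C\[C@@]2(C)O[C@@H]2[C@@H](O[Si](C(C)C)(C(C)C)C(C)C)[C@H](C(=C)C(=O)OC)[C@@H]1OC(=O)[C@@]4(C)O[C@@H]4C | intermediate
29 | C10 selenoxide of 28 | O=C1C(C(=O)OC)([Se](=O)c3ccccc3)C/C=C\[C@@]2(C)O[C@@H]2[C@@H](O[Si](C(C)C)(C(C)C)C(C)C)[C@H](C(=C)C(=O)OC)[C@@H]1OC(=O)[C@@]4(C)O[C@@H]4C | intermediate
30 | ten-membered C9 ketone with C10=C1 (C9 cis to C2) and (Z)-C2=C3; C8 epoxy ester; C6 silyl ether; C7 propenoate | O=C1/C(C(=O)OC)=C\C=C/[C@@]2(C)O[C@@H]2[C@@H](O[Si](C(C)C)(C(C)C)C(C)C)[C@H](C(=C)C(=O)OC)[C@@H]1OC(=O)[C@@]3(C)O[C@@H]3C | intermediate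
31 | (9S)-alcohol from 30 | O[C@H]1/C(C(=O)OC)=C\C=C/[C@@]2(C)O[C@@H]2[C@@H](O[Si](C(C)C)(C(C)C)C(C)C)[C@H](C(=C)C(=O)OC)[C@@H]1OC(=O)[C@@]3(C)O[C@@H]3C | intermediate
32 | (9S)-acetate of 31 | CC(=O)O[C@H]1/C(C(=O)OC)=C\C=C/[C@@]2(C)O[C@@H]2[C@@H](O[Si](C(C)C)(C(C)C)C(C)C)[C@H](C(=C)C(=O)OC)[C@@H]1OC(=O)[C@@]3(C)O[C@@H]3C | intermediate
33 | C6 alcohol from 32 (methyl propenoate not yet lactonised) | CC(=O)O[C@H]1/C(C(=O)OC)=C\C=C/[C@@]2(C)O[C@@H]2[C@@H](O)[C@H](C(=C)C(=O)OC)[C@@H]1OC(=O)[C@@]3(C)O[C@@H]3C | intermediate
34 | CNP0229507.7: (4R,5R,6S,7R,8S,9S)-4,5-epoxygermacra-1(10),2,11(13)-trien-12,6-olide with C14 methyl ester, 9-acetate and 8-[(2S,3R)-2,3-dimethyloxirane-2-carboxylate] | C=C1C(=O)O[C@H]2[C@H]1[C@H](OC(=O)[C@@]1(C)O[C@@H]1C)[C@@H](OC(C)=O)/C(C(=O)OC)=C\C=C/[C@@]1(C)O[C@H]21 | target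

## Step count and least certain steps

Total step count: 25. Longest linear sequence: 23 steps (steps 1–18 and 21–25); the side-chain acid 25 is made in 2 steps (19–20) and joins at step 21.

**Step 18 (key step).** The dianion may not rearrange through C8. A shift through C9 (anionic oxy-Claisen type), addition of the C10 enolate to C7, or deprotonation at C6 or C13 of the enoate could consume it. The face of C7=C11 may be poorly differentiated on the flexible ring, and the C8 alkoxide may close onto the C12 ester before the quench. Fallback, known chemistry, with the rearrangement moved in front of ring closure: setting out from 17, Lindlar semihydrogenation gives the open-chain (Z)-alkene F1. Treatment of F1 with LiN(iPr)2 (2.2 equiv, THF, −78 °C) uses the established enolate [2,3]-Wittig shift of open-chain α-allyloxy carbonyl compounds and should give the open-chain hydroxy keto ester F2. Yamaguchi esterification with 25 gives the C8 epoxy ester F3, DDQ frees the (Z)-allylic alcohol F4, and CBr4/PPh3 gives the (Z)-allylic bromide F5. Cs2CO3 at high dilution then closes the ten-membered ring by C10–C1 alkylation, the classical ring closure of germacranes, and the route is rejoined at 27.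

**Step 13 (etherification).** The primary alkoxide of 15 lives for hours under NaH. It may open the epoxide at C5 (6-exo attack, made possible by the cis relation of C6 and C13), add to another enoate, or induce silyl transfer. Fallback, neutral carbenoid chemistry in place of an alkoxide: setting out from 15, Rh2(OAc)4-catalysed O–H insertion of the carbenoid from methyl 4-diazo-3-oxobutanoate F8 should give 17 directly.

**Step 16 (macrocyclisation, with step 17).** A thirteen-membered ring holding the linear C1–C2≡C3–C4 unit may close slowly. Intermolecular alkylation, O-alkylation or seven-ring conjugate addition of C10 to C7 could then take over, and semihydrogenation of the strained product may overrun. Fallback, reduction before ring closure: setting out from 17, Lindlar semihydrogenation gives the (Z)-alkene F1 (as above), DDQ gives the (Z)-allylic alcohol F6, and CBr4/PPh3 with 2,6-lutidine gives the (Z)-allylic bromide F7. Cs2CO3 at high dilution then closes the ring, helped by the turn of the cis alkene, and arrives directly at 21. The price is that F6 can cyclise onto C4 to a dihydrofuran, so it must be kept buffered and used at once.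

**Step 10 (Morita–Baylis–Hillman).** Slow conversion under amine catalysis leaves time for enolisation of the aldehyde, with epimerisation at C6 or β-elimination that opens the epoxide. Fallback, a pre-formed vinyl metal in place of amine catalysis: setting out from 10, addition of [1-(methoxycarbonyl)ethenyl]diisobutylaluminium F9 (from methyl propiolate, i-Bu2AlH and N-methylmorpholine N-oxide, THF, 0 °C) should give 12 without base.

**Step 7 (directed epoxidation).** The enyne alkene is electron-poor, so the hydrogen-bonded pathway may be slow and undirected attack may erode facial selectivity. Fallback, reagent control in place of substrate direction: setting out from 7, Shi epoxidation with the fructose-derived ketone catalyst of the matching enantiomeric series (KHSO5, pH 10.5 buffer, MeCN–dimethoxymethane, 0 °C) gives 8; no new compound arises.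

**Step 23 (reduction at C9).** Hydride may add in conjugate fashion to the doubly activated diene or to the wrong face of the ketone, and the C8 acyl group may move to O9 once the alkoxide forms. Fallback, reagent-controlled 1,2-reduction: setting out from 30, reduction with catecholborane and the oxazaborolidine catalyst (CBS reduction) of the enantiomer that delivers hydride to the required face gives 31; no new compound arises.

## Further compounds

F1 | step 18 | methyl (2E,4S,5R,6R,7Z)-5,6-epoxy-2-[(4-methoxy-2,4-dioxobutoxy)methyl]-9-[(4-methoxybenzyl)oxy]-6-methyl-4-[(triisopropylsilyl)oxy]nona-2,7-dienoate | COc1ccc(COC/C=C\[C@@]2(C)O[C@@H]2[C@@H](O[Si](C(C)C)(C(C)C)C(C)C)/C=C(C(=O)OC)\COCC(=O)CC(=O)OC)cc1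
F2 | step 18 | open-chain rearrangement product: (8S)-hydroxy β-keto ester with (7R)-[1-(methoxycarbonyl)ethenyl] group, (Z)-C2=C3, C1 4-methoxybenzyl ether | COc1ccc(COC/C=C\[C@@]2(C)O[C@@H]2[C@@H](O[Si](C(C)C)(C(C)C)C(C)C)[C@H](C(=C)C(=O)OC)[C@H](O)C(=O)CC(=O)OC)cc1
F3 | step 18 | C8 (2S,3R)-2,3-dimethyloxirane-2-carboxylate of F2 | COc1ccc(COC/C=C\[C@@]2(C)O[C@@H]2[C@@H](O[Si](C(C)C)(C(C)C)C(C)C)[C@H](C(=C)C(=O)OC)[C@H](OC(=O)[C@@]3(C)O[C@@H]3C)C(=O)CC(=O)OC)cc1
F4 | step 18 | (Z)-allylic C1 alcohol from F3 | OC/C=C\[C@@]1(C)O[C@@H]1[C@@H](O[Si](C(C)C)(C(C)C)C(C)C)[C@H](C(=C)C(=O)OC)[C@H](OC(=O)[C@@]2(C)O[C@@H]2C)C(=O)CC(=O)OC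
F5 | step 18 | (Z)-allylic C1 bromide from F4 | BrC/C=C\[C@@]1(C)O[C@@H]1[C@@H](O[Si](C(C)C)(C(C)C)C(C)C)[C@H](C(=C)C(=O)OC)[C@H](OC(=O)[C@@]2(C)O[C@@H]2C)C(=O)CC(=O)OC
F6 | step 16 | methyl (2E,4S,5R,6R,7Z)-5,6-epoxy-9-hydroxy-2-[(4-methoxy-2,4-dioxobutoxy)methyl]-6-methyl-4-[(triisopropylsilyl)oxy]nona-2,7-dienoate | OC/C=C\[C@@]1(C)O[C@@H]1[C@@H](O[Si](C(C)C)(C(C)C)C(C)C)/C=C(C(=O)OC)\COCC(=O)CC(=O)OC
F7 | step 16 | methyl (2E,4S,5R,6R,7Z)-9-bromo-5,6-epoxy-2-[(4-methoxy-2,4-dioxobutoxy)methyl]-6-methyl-4-[(triisopropylsilyl)oxy]nona-2,7-dienoate | BrC/C=C\[C@@]1(C)O[C@@H]1[C@@H](O[Si](C(C)C)(C(C)C)C(C)C)/C=C(C(=O)OC)\COCC(=O)CC(=O)OC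
F8 | step 13 | methyl 4-diazo-3-oxobutanoate | COC(=O)CC(=O)C=[N+]=[N-]
F9 | step 10 | methyl 2-(diisobutylalumanyl)prop-2-enoate | C=C(C(=O)OC)[Al](CC(C)C)CC(C)C
F0 | step 7 | none | none
F0 | step 23 | none | none
A1 | alternative 1 | 2-[(4-methoxybenzyl)oxy]-3-methylcyclohepta-2,4,6-trien-1-one | COc1ccc(COC2=C(C)C=CC=CC2=O)cc1
A2 | alternative 1 | (1E,3E)-buta-1,3-diene-1,4-diyl diacetate | CC(=O)O/C=C/C=C/OC(C)=O
A3 | alternative 1 | exo bicyclo[4.4.1]undeca-2,4,8-trien-11-one with C6 and C9 acetates and bridgehead C5 4-methoxybenzyl ether | O=C1[C@]2(OCc3ccc(OC)cc3)C(C)=CC=C[C@H]1[C@H](OC(C)=O)C=C[C@@H]2OC(C)=O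
A4 | alternative 2 | decalin epoxy ketone (C2 ketone, C3–C8 epoxide at the ring fusion; epoxide configuration left open) | CC(C)(C)[Si](C)(C)OCC[C@H]1[C@H](O[Si](C)(C)C(C)(C)C)[C@@H]2OC(C)(C)O[C@]2(C)C3(O4)C(=O)C[C@@H](C(=O)OC)[C@H](OCc5ccc(OC)cc5)C134
A5 | alternative 2 | ten-membered cycloalkynone (C2≡C3, C8 ketone) with C4 to C7 and C9 stereocentres in place | CC(C)(C)[Si](C)(C)OCC[C@H]1[C@H](O[Si](C)(C)C(C)(C)C)[C@@H]2OC(C)(C)O[C@]2(C)C#CC[C@@H](C(=O)OC)[C@H](OCc3ccc(OC)cc3)C1=O
A6 | alternative 3 | cis-fused hexalin (C5–C10 bond, C1=C2 and C3=C4 diene; C5 and C10 configuration left open) carrying lactone, C9 acetate and C8 silyl ether | O=C1C(=C)[C@H]2[C@H](O1)C3C(C)=CC=CC3(C(=O)OC)[C@H](OC(C)=O)[C@H]2O[Si](C)(C)C(C)(C)C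
A7 | alternative 3 | ten-membered C1(10),C2,C4 trienoate carrying lactone, C9 acetate and C8 silyl ether | O=C1C(=C)[C@H]2[C@H](O1)/C=C(C)/C=C\C=C(C(=O)OC)/[C@H](OC(C)=O)[C@H]2O[Si](C)(C)C(C)(C)C
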